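I start from something I take as unchanged within a run: at a given temperature, each Q meets J with the same chance per unit of [J] and of time, however much Q has already gone. So I work with the fraction left and not with the fraction made, because the logarithm of [Q] charged over [Q] left simply adds up [J] over time.

| flask | Q | J | temperature | remark | time |
|---|---|---|---|---|---|
| zeta | 10 mM | 4 mM | 0 °C | run made earlier |  |
| gamma | 10 mM | 16 mM | 35 °C | run made earlier |  |
| delta | 20 mM | 8 mM | 0 °C | run made earlier |  |
| maple | 10 mM | 8.00 mM | 5 °C |  | 25 h |
| larch | 10 mM | 8.00 mM | 35 °C |  | 25 h |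
| cedar | 10 mM | 8.00 mM | 65 °C |  | 25 h |

| run | time / h | E / % | Q / % |
|---|---|---|---|
| zeta | 4.00 | 6 | 95 |
| zeta | 8.00 | 3 | 95 |
| zeta | 12.0 | 9 | 91 |
| zeta | 15.0 | 9 | 88 |
| gamma | 0.833 | 15 | 71 |
| gamma | 2.00 | 25 | 54 |
| gamma | 2.50 | 28 | 52 |
| gamma | 3.00 | 30 | 50 |
| delta | 2.00 | 3 | 97 |
| delta | 5.00 | 5 | 95 |
| delta | 10.0 | 9 | 89 |
| delta | 15.0 | 10 | 81 |

(readings scatter by 2 percentage points)

1. which flask leads in amount of E, in percent of the Q charged ("all alike" within 1.5 percentage points) (maple / larch / cedar / all alike)
2. how much E is there at the end, in percent of the Q charged: maple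
3. how much E is there at the end, in percent of the Q charged: larch
4. how much E is there at the end, in percent of the Q charged: cedar

The cold runs test this: at 15.0 h the zeta run, with 4 mM of J, reads 0.128, and the delta run, with 8 mM, reads 0.211, a ratio of 1.65 that carries the scatter of the readings.

Read down the gamma table, the dose, which is the logarithm of Q charged over Q left, goes 0.342, then 0.616, then 0.693. The times of these rows are 0.833 h, 2.00 h and 3.00 h.

The first row climbs at 0.411 h⁻¹, but the last stretch climbs at 0.0770 h⁻¹, which is slower. So [J] has sunk in the gamma run, yet Q has lost 5.00 mM of the 16 mM of J charged. I therefore read J as dying largely by itself, in proportion to its own [J].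

Then the sum of [J] over time scales with the charge at 35 °C. Larch holds half of the gamma charge of J and the same charge of Q, so I reckon a dose of 0.347 by 3.00 h, which leaves 70.7% of its Q at that time. The gamma dose is still climbing at that time, so I commit to this as the lower mark of the larch dose at 25 h.

The forecast names maple as leader, with 24%, 20% and 11% for maple, larch and cedar, on the ground that “The gamma run stalls faster than J use by Q explains”.

The simulation puts E at 18.0% in maple, 32.7% in larch and 15.2% in cedar, so larch leads.

    Q + J → E + X (k = 0.0107 M⁻¹ s⁻¹, Ea = 56.0 kJ mol⁻¹)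
    J + E ⇌ D + X (K = 1.70, k = 0.0436 M⁻¹ s⁻¹, Ea = 56.0 kJ mol⁻¹, ΔH = −17.0 kJ mol⁻¹)
    J → Z (k = 1.25 × 10⁻⁴ s⁻¹, Ea = 91.0 kJ mol⁻¹)
    (constants at 35 °C)

Larch ends with Q at 67%, a dose of 0.400, above my lower mark of 0.347, and J, the limiting reagent, is down to 0.083% of its charge. Cedar took the same charge of J, yet its Q ends at 85%, a dose of 0.165, smaller than in larch. The main reason cedar holds so little E is the turning of J into Z: the cedar run without that turning holds 80.0% of E, not 15.2%.

All runs come from a simulation with made-up constants.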